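**Retrosynthetic overview**
1. Last bond: C(sp3)–C(sp2) between the homoallylic CH2 and the alkene CH, by B-alkyl Suzuki–Miyaura coupling of a C11 vinyl-dioxane ester (15 non-hydrogen atoms, as its 9-BBN adduct) with a C14 (E)-vinyl iodide enone (16 non-hydrogen atoms).
2. Iodide half: the E-trisubstituted alkene comes from Zr-catalysed carboalumination/iodination of a terminal alkyne; the side chain is attached by Stork–Danheiser addition to 3-ethoxy-2,6,6-trimethylcyclohexenone (from cyclohexane-1,3-dione).
3. Dioxane half: tertiary C–OO by invertive perhydrolysis of an epoxide derived from (S)-2-methylglycidol; ring closure by invertive SN2 attack of the hydroperoxide on a secondary mesylate set up by Roush syn-crotylation; the crotyl vinyl group is degraded to the methyl ester.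
4. Ring order: the carbocycle (ring A) is present from the start; the 1,2-dioxane (ring B) is closed in step 18; the halves are joined in step 24.

Assumption: the target is the (2S,3S,6R) isomer with an E side-chain alkene, as the SMILES encodes; stereocentres in the racemic ring-A intermediates are destroyed before the coupling and are written without configuration.

**Iodide half**

Step 1
Reactants: 1 but-3-yn-1-ol
Product: 4 4-(trimethylsilyl)but-3-yn-1-ol, via dilithio derivative 2 (not isolated), via bis-silyl compound 3 (not isolated)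
Conditions: n-BuLi (2.2 equiv), THF, −78 °C; Me3SiCl (2.3 equiv), −78 °C → rt; then 1 M HCl, rt
Reagents that add atoms: chlorotrimethylsilane, C[Si](C)(C)Cl
Why: Double deprotonation and bis-silylation, followed by acidic cleavage of the labile O–Si bond, leaves the C-silylated alkyne (alkyne C-silylation), masking the acidic alkyne proton for the later organolithium step.

Step 2
Reactants: 4 4-(trimethylsilyl)but-3-yn-1-ol
Product: 5 (4-iodobut-1-yn-1-yl)trimethylsilane
Conditions: PPh3, I2, imidazole, CH2Cl2, 0 °C → rt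
Reagents that add atoms: iodine, II
Why: Appel-type iodination converts the primary alcohol to the iodide by SN2 displacement of the alkoxyphosphonium ion; the silyl alkyne is inert.

Step 3
Reactants: 6 cyclohexane-1,3-dione
Product: 7 2-methylcyclohexane-1,3-dione
Conditions: MeI, NaOH, H2O/1,4-dioxane, 65 °C
Reagents that add atoms: iodomethane, CI
Why: C-alkylation of the stabilised 1,3-diketone enolate at the doubly activated C2 (enolate alkylation).

Step 4
Reactants: 7 2-methylcyclohexane-1,3-dione
Product: 8 3-ethoxy-2-methylcyclohex-2-en-1-one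
Conditions: EtOH, p-TsOH·H2O (cat.), toluene, reflux (Dean–Stark)
Reagents that add atoms: ethanol, CCO
Why: Acid-catalysed vinylogous esterification with azeotropic removal of water gives the β-alkoxy enone needed for Stork–Danheiser chemistry.

Step 5
Reactants: 8 3-ethoxy-2-methylcyclohex-2-en-1-one
Product: 10 3-ethoxy-2,6-dimethylcyclohex-2-en-1-one (racemic), via lithium enolate 9 (not isolated)
Conditions: LiN(iPr)2, THF, −78 °C; then MeI, −78 → 0 °C
Reagents that add atoms: iodomethane, CI
Why: Kinetic deprotonation of the vinylogous ester occurs at the α′-CH2 and the cross-conjugated enolate is C-methylated (Stork–Danheiser alkylation); the new centre is racemic and is erased in step 6.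

Step 6
Reactants: 10 3-ethoxy-2,6-dimethylcyclohex-2-en-1-one (racemic)
Product: 12 3-ethoxy-2,6,6-trimethylcyclohex-2-en-1-one, via lithium enolate 11 (not isolated)
Conditions: LiN(iPr)2, THF, −78 °C; then MeI, −78 → 0 °C
Reagents that add atoms: iodomethane, CI
Why: A second kinetic α′-deprotonation and methylation (enolate alkylation) installs the gem-dimethyl group at the only enolisable α′ position.

Step 7
Reactants: 12 3-ethoxy-2,6,6-trimethylcyclohex-2-en-1-one; 5 (4-iodobut-1-yn-1-yl)trimethylsilane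
Product: 15 2,4,4-trimethyl-3-[4-(trimethylsilyl)but-3-yn-1-yl]cyclohex-2-en-1-one, via organolithium 13 (not isolated), via lithium alkoxide 14 (not isolated)
Conditions: 5, t-BuLi (2.1 equiv), Et2O/pentane, −78 °C; then 12, −78 → 0 °C; then 1 M HCl, THF, rt
Reagents that add atoms: water, O
Why: Iodine–lithium exchange gives a primary alkyllithium that adds 1,2 to the non-enolisable vinylogous-ester carbonyl, and acid hydrolysis of the enol ether with loss of the tertiary hydroxyl transposes the carbonyl (Stork–Danheiser sequence), placing the side chain next to the gem-dimethyl carbon.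

Step 8
Reactants: 15 2,4,4-trimethyl-3-[4-(trimethylsilyl)but-3-yn-1-yl]cyclohex-2-en-1-one
Product: 16 3-(but-3-yn-1-yl)-2,4,4-trimethylcyclohex-2-en-1-one
Conditions: K2CO3 (0.2 equiv), MeOH, rt
Reagents that add atoms: none
Why: Base-catalysed methanolysis cleaves the C(sp)–Si bond (protodesilylation) without touching the enone.

Step 9
Reactants: 16 3-(but-3-yn-1-yl)-2,4,4-trimethylcyclohex-2-en-1-one
Product: 17 3-(but-3-yn-1-yl)-2,4,4-trimethylcyclohex-2-en-1-ol (racemic)
Conditions: NaBH4, CeCl3·7H2O, MeOH, 0 °C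
Reagents that add atoms: none
Why: Luche 1,2-reduction masks the ketone as the allylic alcohol, because a free ketone would be methylated by AlMe3 in step 10; the carbinol centre is racemic and is re-oxidised in step 11.

Step 10
Reactants: 17 3-(but-3-yn-1-yl)-2,4,4-trimethylcyclohex-2-en-1-ol (racemic)
Product: 19 3-[(3E)-4-iodo-3-methylbut-3-en-1-yl]-2,4,4-trimethylcyclohex-2-en-1-ol (racemic), via alkenylalane 18 (not isolated)
Conditions: AlMe3 (3.5 equiv), Cp2ZrCl2 (0.25 equiv), CH2Cl2, 0 °C → rt; then I2, THF, −30 → 0 °C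
Reagents that add atoms: trimethylaluminium, C[Al](C)C; iodine, II
Why: Negishi Zr-catalysed carboalumination adds Me–Al syn across the terminal alkyne with aluminium at the terminus (the hydroxyl is carried as its aluminium alkoxide), and iodinolysis with retention gives the (E)-2-methyl-1-iodoalkene, fixing the alkene geometry of the target.

Step 11
Reactants: 19 3-[(3E)-4-iodo-3-methylbut-3-en-1-yl]-2,4,4-trimethylcyclohex-2-en-1-ol (racemic)
Product: 20 3-[(3E)-4-iodo-3-methylbut-3-en-1-yl]-2,4,4-trimethylcyclohex-2-en-1-one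
Conditions: MnO2 (15 equiv), CH2Cl2, rt
Reagents that add atoms: none
Why: Allylic alcohol oxidation with MnO2 restores the enone and leaves the vinyl iodide untouched.

**Dioxane half**

Step 12
Reactants: 21 [(2S)-2-methyloxiran-2-yl]methanol
Product: 22 (2R)-2-methylhex-5-ene-1,2-diol
Conditions: CH2=CHCH2MgCl (2.5 equiv), CuI (10 mol%), THF, −30 → 0 °C; aqueous NH4Cl work-up
Reagents that add atoms: allylmagnesium chloride, C=CC[Mg]Cl
Why: Cu-catalysed Grignard opening of the epoxide at its unsubstituted carbon (SN2) extends the chain without touching the quaternary stereocentre, which is carried over from (S)-2-methylglycidol.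

Step 13
Reactants: 22 (2R)-2-methylhex-5-ene-1,2-diol
Product: 24 (2R)-2-(but-3-en-1-yl)-2-methyloxirane, via monotosylate 23 (not isolated)
Conditions: TsCl (1.05 equiv), Et3N, DMAP (cat.), CH2Cl2, 0 °C; then K2CO3, MeOH, rt
Reagents that add atoms: none
Why: Selective sulfonylation of the primary hydroxyl and intramolecular Williamson closure (3-exo-tet) re-form a 2,2-disubstituted epoxide with the tertiary C–O bond, and so the stereocentre, intact.

Step 14
Reactants: 24 (2R)-2-(but-3-en-1-yl)-2-methyloxirane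
Product: 26 3-[(2R)-2-methyloxiran-2-yl]propanal, via ozonide 25 (not isolated)
Conditions: O3, CH2Cl2, −78 °C; then PPh3, −78 °C → rt
Reagents that add atoms: ozone, O=[O+][O-]
Why: Ozonolysis of the terminal alkene with reductive work-up gives the aldehyde; the epoxide is inert to ozone and PPh3.

Step 15
Reactants: 26 3-[(2R)-2-methyloxiran-2-yl]propanal
Product: 27 (3R,4R)-3-methyl-6-[(2R)-2-methyloxiran-2-yl]hex-1-en-4-ol
Conditions: (R,R)-diisopropyl tartrate (Z)-crotylboronate (1.5 equiv), 4 Å MS, toluene, −78 °C; aqueous work-up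
Reagents that add atoms: diisopropyl (4R,5R)-2-[(2Z)-but-2-en-1-yl]-1,3,2-dioxaborolane-4,5-dicarboxylate, CC(C)OC(=O)[C@@H]1OB(C/C=C\C)O[C@H]1C(=O)OC(C)C
Why: Roush asymmetric crotylboration through a chair Zimmerman–Traxler transition state: the Z-crotyl geometry gives the 3,4-syn relationship and the (R,R)-tartrate directs si-face attack to set (3R,4R) (reagent control, about 9:1; the minor diastereomer is removed by chromatography), under Lewis-acid-free conditions that spare the epoxide.

Step 16
Reactants: 27 (3R,4R)-3-methyl-6-[(2R)-2-methyloxiran-2-yl]hex-1-en-4-ol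
Product: 28 (3R,4R)-3-methyl-6-[(2R)-2-methyloxiran-2-yl]hex-1-en-4-yl methanesulfonate
Conditions: MsCl, Et3N, CH2Cl2, −20 → 0 °C
Reagents that add atoms: methanesulfonyl chloride, CS(=O)(=O)Cl
Why: Mesylation (sulfonate ester formation) turns the secondary hydroxyl into the leaving group for ring closure and stops it from opening the epoxide in the acid-catalysed step that follows.

Step 17
Reactants: 28 (3R,4R)-3-methyl-6-[(2R)-2-methyloxiran-2-yl]hex-1-en-4-yl methanesulfonate
Product: 29 (3R,4R,7S)-7-hydroperoxy-8-hydroxy-3,7-dimethyloct-1-en-4-yl methanesulfonate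
Conditions: anhydrous H2O2 in Et2O (10 equiv), H3PMo12O40 (5 mol%), Et2O, rt
Reagents that add atoms: hydrogen peroxide, OO
Why: Phosphomolybdic-acid-catalysed perhydrolysis: H2O2 opens the activated epoxide at the tertiary carbon in a borderline SN2 process with inversion, creating the tertiary C–OOH centre (7S) that becomes the quaternary ring carbon of the target.

Step 18
Reactants: 29 (3R,4R,7S)-7-hydroperoxy-8-hydroxy-3,7-dimethyloct-1-en-4-yl methanesulfonate
Product: 30 {(3S,6S)-6-[(2R)-but-3-en-2-yl]-3-methyl-1,2-dioxan-3-yl}methanol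
Conditions: CsOH·H2O (1.1 equiv), DMF, 0 °C → rt
Reagents that add atoms: none
Why: The hydroperoxide, far more acidic than the alcohol, is deprotonated selectively and displaces the secondary mesylate in a 6-exo-tet SN2 reaction (intramolecular peroxide alkylation), closing the 1,2-dioxane with inversion at the ring CH carbon.

Step 19
Reactants: 30 {(3S,6S)-6-[(2R)-but-3-en-2-yl]-3-methyl-1,2-dioxan-3-yl}methanol
Product: 32 (2S)-2-[(3S,6S)-6-(hydroxymethyl)-6-methyl-1,2-dioxan-3-yl]propanal, via ozonide 31 (not isolated)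
Conditions: O3, CH2Cl2, −78 °C; then PPh3 (1.1 equiv), −78 → 0 °C
Reagents that add atoms: ozone, O=[O+][O-]
Why: Ozonolysis of the vinyl group with reductive work-up unmasks the aldehyde; dialkyl peroxides survive ozone and brief exposure to PPh3 at low temperature.

Step 20
Reactants: 32 (2S)-2-[(3S,6S)-6-(hydroxymethyl)-6-methyl-1,2-dioxan-3-yl]propanal
Product: 33 (2S)-2-[(3S,6S)-6-(hydroxymethyl)-6-methyl-1,2-dioxan-3-yl]propanoic acid
Conditions: NaClO2, NaH2PO4, 2-methylbut-2-ene, t-BuOH/H2O, 0 °C → rt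
Reagents that add atoms: sodium chlorite, [Na+].[O-]Cl=O
Why: Pinnick oxidation converts the aldehyde to the acid under buffered conditions that neither epimerise the α-centre nor touch the peroxide or the primary alcohol.

Step 21
Reactants: 33 (2S)-2-[(3S,6S)-6-(hydroxymethyl)-6-methyl-1,2-dioxan-3-yl]propanoic acid
Product: 34 methyl (2S)-2-[(3S,6S)-6-(hydroxymethyl)-6-methyl-1,2-dioxan-3-yl]propanoate
Conditions: Me3SiCHN2, MeOH/toluene, 0 °C
Reagents that add atoms: (trimethylsilyl)diazomethane, C[Si](C)(C)C=[N+]=[N-]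
Why: Esterification under neutral conditions: diazomethane released in situ O-methylates the carboxylic acid, so the base-sensitive β-peroxy carbonyl unit is never exposed to base.

Step 22
Reactants: 34 methyl (2S)-2-[(3S,6S)-6-(hydroxymethyl)-6-methyl-1,2-dioxan-3-yl]propanoate
Product: 35 methyl (2S)-2-[(3S,6S)-6-formyl-6-methyl-1,2-dioxan-3-yl]propanoate
Conditions: Dess–Martin periodinane, CH2Cl2, 0 °C → rt
Reagents that add atoms: none
Why: Dess–Martin oxidation of the neopentyl-type primary alcohol gives the non-enolisable α-peroxy aldehyde under mild, non-basic conditions.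

Step 23
Reactants: 35 methyl (2S)-2-[(3S,6S)-6-formyl-6-methyl-1,2-dioxan-3-yl]propanoate
Product: 36 methyl (2S)-2-[(3S,6S)-6-ethenyl-6-methyl-1,2-dioxan-3-yl]propanoate
Conditions: Ph3PCH3Br (1.3 equiv), KN(SiMe3)2 (1.2 equiv), THF, 0 °C; then 35, −78 → 0 °C
Reagents that add atoms: methyltriphenylphosphonium bromide, C[P+](c1ccccc1)(c1ccccc1)c1ccccc1.[Br-]
Why: Wittig methylenation at low temperature with a slight deficit of base installs the vinyl group without enolising the ester.

**Fragment union**

Step 24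
Reactants: 36 methyl (2S)-2-[(3S,6S)-6-ethenyl-6-methyl-1,2-dioxan-3-yl]propanoate; 20 3-[(3E)-4-iodo-3-methylbut-3-en-1-yl]-2,4,4-trimethylcyclohex-2-en-1-one
Product: 38 methyl (2S)-2-[(3S,6R)-6-methyl-6-[(3E)-4-methyl-6-(2,6,6-trimethyl-3-oxocyclohex-1-en-1-yl)hex-3-en-1-yl]-1,2-dioxan-3-yl]propanoate, via alkylborane 37 (not isolated)
Conditions: 36, 9-BBN (1.3 equiv), THF, 0 °C → rt; then 20, PdCl2(dppf) (8 mol%), AsPh3 (8 mol%), Cs2CO3 (3 equiv), DMF/H2O, rt
Reagents that add atoms: none
Why: Anti-Markovnikov hydroboration of the vinyl group and B-alkyl Suzuki–Miyaura coupling (oxidative addition of zerovalent palladium into the C–I bond, transmetalation, reductive elimination) join the halves with retention of the E geometry; ester, enone and dialkyl peroxide are expected to tolerate these room-temperature conditions.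

**Compound list**
1 | but-3-yn-1-ol | C#CCCO | starting material
2 | lithium 4-lithiobut-3-yn-1-olate (dilithio derivative; not isolated) | [Li]C#CCCO[Li] | intermediate
3 | trimethyl{[4-(trimethylsilyl)but-3-yn-1-yl]oxy}silane (bis-silyl compound; not isolated) | C[Si](C)(C)C#CCCO[Si](C)(C)C | intermediate
4 | 4-(trimethylsilyl)but-3-yn-1-ol | C[Si](C)(C)C#CCCO | intermediate
5 | (4-iodobut-1-yn-1-yl)trimethylsilane | C[Si](C)(C)C#CCCI | intermediate
6 | cyclohexane-1,3-dione | O=C1CCCC(=O)C1 | starting material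
7 | 2-methylcyclohexane-1,3-dione | CC1C(=O)CCCC1=O | intermediate
8 | 3-ethoxy-2-methylcyclohex-2-en-1-one | CCOC1=C(C)C(=O)CCC1 | intermediate
9 | lithium 5-ethoxy-6-methylcyclohexa-1,5-dien-1-olate (lithium enolate; not isolated) | [Li]OC1=CCCC(OCC)=C1C | intermediate
10 | 3-ethoxy-2,6-dimethylcyclohex-2-en-1-one (racemic) | CCOC1=C(C)C(=O)C(C)CC1 | intermediate
11 | lithium 5-ethoxy-2,6-dimethylcyclohexa-1,5-dien-1-olate (lithium enolate; not isolated) | [Li]OC1=C(C)CCC(OCC)=C1C | intermediate
12 | 3-ethoxy-2,6,6-trimethylcyclohex-2-en-1-one | CCOC1=C(C)C(=O)C(C)(C)CC1 | intermediate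
13 | [4-(trimethylsilyl)but-3-yn-1-yl]lithium (organolithium; not isolated) | [Li]CCC#C[Si](C)(C)C | intermediate
14 | lithium 3-ethoxy-2,6,6-trimethyl-1-[4-(trimethylsilyl)but-3-yn-1-yl]cyclohex-2-en-1-olate (racemic; lithium alkoxide; not isolated) | CCOC1=C(C)C(O[Li])(CCC#C[Si](C)(C)C)C(C)(C)CC1 | intermediate
15 | 2,4,4-trimethyl-3-[4-(trimethylsilyl)but-3-yn-1-yl]cyclohex-2-en-1-one | CC1=C(CCC#C[Si](C)(C)C)C(C)(C)CCC1=O | intermediate
16 | 3-(but-3-yn-1-yl)-2,4,4-trimethylcyclohex-2-en-1-one | CC1=C(CCC#C)C(C)(C)CCC1=O | intermediate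
17 | 3-(but-3-yn-1-yl)-2,4,4-trimethylcyclohex-2-en-1-ol (racemic) | CC1=C(CCC#C)C(C)(C)CCC1O | intermediate
18 | {(1E)-4-[3-(dimethylalumanyloxy)-2,6,6-trimethylcyclohex-1-en-1-yl]-2-methylbut-1-en-1-yl}dimethylalumane (racemic; alkenylalane; not isolated) | C[Al](C)/C=C(\C)CCC1=C(C)C(O[Al](C)C)CCC1(C)C | intermediate
19 | 3-[(3E)-4-iodo-3-methylbut-3-en-1-yl]-2,4,4-trimethylcyclohex-2-en-1-ol (racemic) | CC1=C(CC/C(C)=C/I)C(C)(C)CCC1O | intermediate
20 | 3-[(3E)-4-iodo-3-methylbut-3-en-1-yl]-2,4,4-trimethylcyclohex-2-en-1-one | CC1=C(CC/C(C)=C/I)C(C)(C)CCC1=O | intermediate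
21 | [(2S)-2-methyloxiran-2-yl]methanol | C[C@]1(CO)CO1 | starting material
22 | (2R)-2-methylhex-5-ene-1,2-diol | C=CCC[C@@](C)(O)CO | intermediate
23 | (2R)-2-hydroxy-2-methylhex-5-en-1-yl 4-methylbenzenesulfonate (monotosylate; not isolated) | C=CCC[C@@](C)(O)COS(=O)(=O)c1ccc(C)cc1 | intermediate
24 | (2R)-2-(but-3-en-1-yl)-2-methyloxirane | C=CCC[C@]1(C)CO1 | intermediate
25 | 3-{2-[(2R)-2-methyloxiran-2-yl]ethyl}-1,2,4-trioxolane (ozonide; not isolated) | C1OC(CC[C@]2(C)CO2)OO1 | intermediate
26 | 3-[(2R)-2-methyloxiran-2-yl]propanal | O=CCC[C@]1(C)CO1 | intermediate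
27 | (3R,4R)-3-methyl-6-[(2R)-2-methyloxiran-2-yl]hex-1-en-4-ol | C=C[C@@H](C)[C@H](O)CC[C@]1(C)CO1 | intermediate
28 | (3R,4R)-3-methyl-6-[(2R)-2-methyloxiran-2-yl]hex-1-en-4-yl methanesulfonate | C=C[C@@H](C)[C@H](OS(C)(=O)=O)CC[C@]1(C)CO1 | intermediate
29 | (3R,4R,7S)-7-hydroperoxy-8-hydroxy-3,7-dimethyloct-1-en-4-yl methanesulfonate | C=C[C@@H](C)[C@H](OS(C)(=O)=O)CC[C@@](C)(CO)OO | intermediate
30 | {(3S,6S)-6-[(2R)-but-3-en-2-yl]-3-methyl-1,2-dioxan-3-yl}methanol | C=C[C@@H](C)[C@@H]1CC[C@@](C)(CO)OO1 | intermediate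
31 | {(3S,6S)-3-methyl-6-[(1S)-1-(1,2,4-trioxolan-3-yl)ethyl]-1,2-dioxan-3-yl}methanol (ozonide; not isolated) | C1OC(OO1)[C@@H](C)[C@@H]2CC[C@@](C)(CO)OO2 | intermediate
32 | (2S)-2-[(3S,6S)-6-(hydroxymethyl)-6-methyl-1,2-dioxan-3-yl]propanal | O=C[C@@H](C)[C@@H]1CC[C@@](C)(CO)OO1 | intermediate
33 | (2S)-2-[(3S,6S)-6-(hydroxymethyl)-6-methyl-1,2-dioxan-3-yl]propanoic acid | OC(=O)[C@@H](C)[C@@H]1CC[C@@](C)(CO)OO1 | intermediate
34 | methyl (2S)-2-[(3S,6S)-6-(hydroxymethyl)-6-methyl-1,2-dioxan-3-yl]propanoate | COC(=O)[C@@H](C)[C@@H]1CC[C@@](C)(CO)OO1 | intermediate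
35 | methyl (2S)-2-[(3S,6S)-6-formyl-6-methyl-1,2-dioxan-3-yl]propanoate | COC(=O)[C@@H](C)[C@@H]1CC[C@@](C)(C=O)OO1 | intermediate
36 | methyl (2S)-2-[(3S,6S)-6-ethenyl-6-methyl-1,2-dioxan-3-yl]propanoate | COC(=O)[C@@H](C)[C@@H]1CC[C@@](C)(C=C)OO1 | intermediate
37 | methyl (2S)-2-{(3S,6R)-6-[2-(9-borabicyclo[3.3.1]nonan-9-yl)ethyl]-6-methyl-1,2-dioxan-3-yl}propanoate (alkylborane; not isolated) | COC(=O)[C@@H](C)[C@@H]1CC[C@@](C)(CCB2C3CCCC2CCC3)OO1 | intermediate
38 | methyl (2S)-2-[(3S,6R)-6-methyl-6-[(3E)-4-methyl-6-(2,6,6-trimethyl-3-oxocyclohex-1-en-1-yl)hex-3-en-1-yl]-1,2-dioxan-3-yl]propanoate | COC(=O)[C@@H](C)[C@@H]1CC[C@@](C)(CC/C=C(\C)CCC2=C(C)C(=O)CCC2(C)C)OO1 | target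

**Step count**
Total: 24 steps. Longest linear sequence: 13 steps (21 → 38, steps 12–24). The other branches are 6 → 38 (10 steps) and 1 → 38 (8 steps).

**Steps most likely to fail, with fallbacks**

Step 17 (perhydrolysis of 28): attack at the tertiary carbon must beat diol formation and must proceed with clean inversion, which is the least certain stereochemical event in the route. The fallback sets out from 28 and reverses the order of C–O bond formation. The mesylate is displaced first with H2O2/KOH in MeOH at 0 °C (intermolecular SN2, inversion) to give (2R)-2-[(3S,4R)-3-hydroperoxy-4-methylhex-5-en-1-yl]-2-methyloxirane F1. The secondary hydroperoxide then opens the epoxide at its tertiary carbon intramolecularly (camphorsulfonic acid cat., CH2Cl2, 0 °C; 6-exo, inversion). This gives 30 directly, and the route continues from 30.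

Step 18 (SN2 closure of 29): a β-branched secondary mesylate is a slow electrophile, and the β-hydroxy hydroperoxide can fragment under base. The fallback sets out from aldehyde 26 and closes the ring by conjugate addition instead. Wittig reaction of 26 with methyl 2-(triphenylphosphoranylidene)propanoate (CH2Cl2, rt) gives methyl (2E)-2-methyl-5-[(2R)-2-methyloxiran-2-yl]pent-2-enoate F2. Perhydrolysis under the step 17 conditions gives methyl (2E,6S)-6-hydroperoxy-7-hydroxy-2,6-dimethylhept-2-enoate F3. Et2NH in CF3CH2OH then triggers intramolecular oxa-Michael addition of the hydroperoxide. The quaternary centre is still set by the epoxide, but the two adjacent centres arise as a diastereomer mixture from which 34 must be separated by HPLC; the route is rejoined at 34.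

Step 24 (hydroboration and palladium catalysis next to the O–O bond): the alkylborane sits three atoms from a peroxide oxygen, and the peroxide must survive the catalyst. The fallback sets out from aldehyde 35 and joins the halves through an alkyne. Ohira–Bestmann homologation (dimethyl (1-diazo-2-oxopropyl)phosphonate, K2CO3, MeOH, 0 °C) gives methyl (2S)-2-[(3S,6S)-6-ethynyl-6-methyl-1,2-dioxan-3-yl]propanoate F4. Sonogashira coupling with 20 (PdCl2(PPh3)2, CuI, Et3N, THF, rt) gives methyl (2S)-2-{(3S,6S)-6-methyl-6-[(3E)-4-methyl-6-(2,6,6-trimethyl-3-oxocyclohex-1-en-1-yl)hex-3-en-1-yn-1-yl]-1,2-dioxan-3-yl}propanoate F5. Diimide (2-nitrobenzenesulfonohydrazide, Et3N, CH2Cl2, rt) then saturates only the triple bond (through the Z-diene), leaving the tri- and tetrasubstituted alkenes and the peroxide untouched, and delivers 38.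

**Further compounds**
F1 | step 17 | (2R)-2-[(3S,4R)-3-hydroperoxy-4-methylhex-5-en-1-yl]-2-methyloxirane | C=C[C@@H](C)[C@@H](OO)CC[C@]1(C)CO1
F2 | step 18 | methyl (2E)-2-methyl-5-[(2R)-2-methyloxiran-2-yl]pent-2-enoate | COC(=O)/C(C)=C/CC[C@]1(C)CO1
F3 | step 18 | methyl (2E,6S)-6-hydroperoxy-7-hydroxy-2,6-dimethylhept-2-enoate | COC(=O)/C(C)=C/CC[C@@](C)(CO)OO
F4 | step 24 | methyl (2S)-2-[(3S,6S)-6-ethynyl-6-methyl-1,2-dioxan-3-yl]propanoate | COC(=O)[C@@H](C)[C@@H]1CC[C@@](C)(C#C)OO1
F5 | step 24 | methyl (2S)-2-{(3S,6S)-6-methyl-6-[(3E)-4-methyl-6-(2,6,6-trimethyl-3-oxocyclohex-1-en-1-yl)hex-3-en-1-yn-1-yl]-1,2-dioxan-3-yl}propanoate | COC(=O)[C@@H](C)[C@@H]1CC[C@@](C)(C#C/C=C(\C)CCC2=C(C)C(=O)CCC2(C)C)OO1
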